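**Plan**

- Retrosynthesis: the acrylic acid C=C is cut first (back to a C5 aldehyde and malonic acid), then the O1–C7a bond of the dihydrofuran, then C2–C3 (aldol), and finally the C3–C3a bond (aryl–CH2 cross-coupling on fluorinated 5-iodovanillin).
- Enabling feature (benzofuran numbering, ring A = benzo ring): O1 is bonded to C7a, and C7a is para to C5, the ring-A carbon that carries the acrylic acid. With C5 as a formyl group and fluorine on C7a, C7a is an SNAr site.
- Forward: ring A is fluorinated and homologated to an arylacetyl imide, the chain is joined to O-benzylsyringaldehyde by a syn aldol, the dihydrofuran (the only ring formed) closes through O1–C7a, and the acrylic acid is attached in the last step but one.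
- Stereochemistry: C2 and C3 are both set in the aldol under control of (S)-4-benzyloxazolidin-2-one and are only carried through afterwards. The E alkene comes from the decarboxylative condensation.
- Protecting groups: the primary alcohol is a trityl ether, not a silyl ether, because both hydroxyls of the diol lie five atoms from C7a and a migrating group would let the wrong oxygen close.

Key step: step 11

Remark: benzofuran numbering (O1, C2, C3, C3a, C4–C7, C7a) is used for the target and its open-chain precursors; (2-ethoxy-2-oxoethyl)zinc bromide 5 is taken as the commercial THF solution.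

**Step 1**
Reactants: 1 5-iodovanillin (4-hydroxy-3-iodo-5-methoxybenzaldehyde)
Product: 3 4-fluoro-3-iodo-5-methoxybenzaldehyde, via aryl fluorosulfonate 2 (not isolated)
Conditions: SO2F2 (1 atm), Me4NF (anhydrous, 3 equiv), DMF, rt to 60 °C
Reagents that add atoms: tetramethylammonium fluoride, C[N+](C)(C)C.[F-] (the fluorine of 3); sulfuryl fluoride, O=S(=O)(F)F (its SO2F group stays only in intermediate 2)
Why: Phenol deoxyfluorination through the aryl fluorosulfonate: the phenoxide is sulfonylated by SO2F2 in the flask and fluoride then replaces fluorosulfate at the ipso carbon, a substitution that the para formyl group accelerates and that leaves the C–I bond alone.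

**Step 2**
Reactants: 3 4-fluoro-3-iodo-5-methoxybenzaldehyde
Product: 4 2-(4-fluoro-3-iodo-5-methoxyphenyl)-1,3-dioxolane
Conditions: ethylene glycol, TsOH (cat.), toluene, reflux, Dean–Stark trap
Reagents that add atoms: ethylene glycol, OCCO
Why: Acid-catalysed acetalisation with azeotropic removal of water; the dioxolane hides the aldehyde from the zinc enolate, the boron enolate and the borohydride of the following steps and also switches off SNAr at the C–F carbon until it is wanted.

**Step 3**
Reactants: 4 2-(4-fluoro-3-iodo-5-methoxyphenyl)-1,3-dioxolane; 5 (2-ethoxy-2-oxoethyl)zinc bromide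
Product: 6 ethyl 2-[5-(1,3-dioxolan-2-yl)-2-fluoro-3-methoxyphenyl]acetate
Conditions: Pd2(dba)3 (cat.), XPhos (cat.), THF, 60 °C
Reagents that add atoms: none
Why: Negishi cross-coupling of a Reformatsky reagent: zerovalent palladium inserts into the C–I bond only, the zinc enolate transmetalates through carbon and reductive elimination forms the aryl–CH2 bond (the later C3a–C3 bond).

**Step 4**
Reactants: 6 ethyl 2-[5-(1,3-dioxolan-2-yl)-2-fluoro-3-methoxyphenyl]acetate
Product: 7 2-[5-(1,3-dioxolan-2-yl)-2-fluoro-3-methoxyphenyl]acetic acid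
Conditions: LiOH, THF/H2O, rt; then 1 M HCl to pH 4, 0 °C
Reagents that add atoms: lithium hydroxide, [Li+].[OH-]
Why: Ester saponification; the dioxolane is stable to hydroxide, the unactivated aryl fluoride is not displaced, and the cold acidification to pH 4 frees the acid without hydrolysing the acetal.

**Step 5**
Reactants: 7 2-[5-(1,3-dioxolan-2-yl)-2-fluoro-3-methoxyphenyl]acetic acid; 8 (S)-4-benzyloxazolidin-2-one
Product: 10 (S)-4-benzyl-3-{2-[5-(1,3-dioxolan-2-yl)-2-fluoro-3-methoxyphenyl]acetyl}oxazolidin-2-one, via mixed pivalic anhydride 9 (not isolated)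
Conditions: PivCl, Et3N, THF, −20 °C; then 8, LiCl, −20 °C to rt
Reagents that add atoms: pivaloyl chloride, CC(C)(C)C(=O)Cl (its acyl group stays only in intermediate 9)
Why: N-Acylation of the oxazolidinone through the mixed pivalic anhydride with LiCl and Et3N, in which the amide nitrogen attacks the less hindered arylacetyl carbonyl.

**Step 6**
Reactants: 11 syringaldehyde (4-hydroxy-3,5-dimethoxybenzaldehyde)
Product: 12 4-benzyloxy-3,5-dimethoxybenzaldehyde
Conditions: BnBr, K2CO3, DMF, 60 °C
Reagents that add atoms: benzyl bromide, BrCc1ccccc1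
Why: Williamson ether synthesis on the phenoxide; the benzyl ether is stable to the boron aldol, to borohydride, to carbonate in DMSO and to hot pyridine, and is removed at the end together with the trityl group.

**Step 7**
Reactants: 10 (S)-4-benzyl-3-{2-[5-(1,3-dioxolan-2-yl)-2-fluoro-3-methoxyphenyl]acetyl}oxazolidin-2-one; 12 4-benzyloxy-3,5-dimethoxybenzaldehyde
Product: 15 (S)-4-benzyl-3-[(2S,3S)-3-(4-benzyloxy-3,5-dimethoxyphenyl)-2-[5-(1,3-dioxolan-2-yl)-2-fluoro-3-methoxyphenyl]-3-hydroxypropanoyl]oxazolidin-2-one, via Z-boron enolate 13 (not isolated), via boron aldolate 14 (not isolated)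
Conditions: Bu2BOTf, iPr2NEt, CH2Cl2, −78 to 0 °C; then 12, −78 to 0 °C; then pH 7 phosphate buffer, MeOH, 30% H2O2, 0 °C
Reagents that add atoms: dibutylboron triflate, CCCCB(CCCC)OS(=O)(=O)C(F)(F)F (its Bu2B group stays only in intermediates 13 and 14)
Why: Evans syn aldol reaction: soft enolisation gives the Z-boron enolate, which adds to the aldehyde through a closed Zimmerman–Traxler chair with the benzyl group of the (S)-auxiliary shielding one enolate face, so that the (2S,3S) syn adduct forms (the two carbons that become C3 and C2 of the benzofuran) and the oxidative work-up only cleaves the B–C and B–O bonds.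

**Step 8**
Reactants: 15 (S)-4-benzyl-3-[(2S,3S)-3-(4-benzyloxy-3,5-dimethoxyphenyl)-2-[5-(1,3-dioxolan-2-yl)-2-fluoro-3-methoxyphenyl]-3-hydroxypropanoyl]oxazolidin-2-one
Product: 16 (1S,2R)-1-(4-benzyloxy-3,5-dimethoxyphenyl)-2-[5-(1,3-dioxolan-2-yl)-2-fluoro-3-methoxyphenyl]propane-1,3-diol
Conditions: LiBH4, MeOH (1 equiv), THF, 0 °C; then H2O
Reagents that add atoms: none
Why: Reductive removal of the auxiliary: LiBH4 reduces the exocyclic imide carbonyl to the primary alcohol and releases the oxazolidinone, the acetal is inert, and the benzylic carbon keeps its geometry (its descriptor changes from S to R only because the CIP priorities change).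

**Step 9**
Reactants: 16 (1S,2R)-1-(4-benzyloxy-3,5-dimethoxyphenyl)-2-[5-(1,3-dioxolan-2-yl)-2-fluoro-3-methoxyphenyl]propane-1,3-diol
Product: 17 3-[(1S,2R)-1-(4-benzyloxy-3,5-dimethoxyphenyl)-1,3-dihydroxypropan-2-yl]-4-fluoro-5-methoxybenzaldehyde
Conditions: 1 M aq. HCl (cat.), THF, rt
Reagents that add atoms: water, O
Why: Acid-catalysed acetal hydrolysis in wet THF restores the formyl group that has to activate C7a, under conditions too mild to ionise the benzylic alcohol.

**Step 10**
Reactants: 17 3-[(1S,2R)-1-(4-benzyloxy-3,5-dimethoxyphenyl)-1,3-dihydroxypropan-2-yl]-4-fluoro-5-methoxybenzaldehyde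
Product: 18 3-[(1S,2R)-1-(4-benzyloxy-3,5-dimethoxyphenyl)-1-hydroxy-3-(trityloxy)propan-2-yl]-4-fluoro-5-methoxybenzaldehyde
Conditions: TrCl, Et3N, DMAP (cat.), CH2Cl2, rt
Reagents that add atoms: trityl chloride, ClC(c1ccccc1)(c1ccccc1)c1ccccc1
Why: Selective O-tritylation of the primary hydroxyl (SN1-type alkylation by the trityl cation, governed by steric demand), which leaves the secondary benzylic hydroxyl free as the nucleophile of the next step and puts on the primary oxygen a group that cannot migrate.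

**Step 11**
Reactants: 18 3-[(1S,2R)-1-(4-benzyloxy-3,5-dimethoxyphenyl)-1-hydroxy-3-(trityloxy)propan-2-yl]-4-fluoro-5-methoxybenzaldehyde
Product: 19 (2S,3R)-2-(4-benzyloxy-3,5-dimethoxyphenyl)-7-methoxy-3-[(trityloxy)methyl]-2,3-dihydrobenzofuran-5-carbaldehyde
Conditions: Cs2CO3, DMSO (dry, dilute), 60 °C
Reagents that add atoms: none
Why: Cs2CO3 in DMSO sets up a small equilibrium concentration of the secondary benzylic alkoxide, which adds to C7a of ring A to give a Meisenheimer anion whose charge is delocalised into the para formyl group at C5, and loss of fluoride restores the arene (addition–elimination, SNAr). The closest known reaction type is the intramolecular SNAr of alkoxides on 4-fluorobenzaldehydes and related activated fluoroarenes, which gives dihydrobenzofurans and chromans. The dihydrofuran ring closes in a 5-exo mode, the new O1–C7a bond lying in the ring and the departing C–F bond outside it. No stereocenter is formed and no bond at C2 or C3 is made or broken, so the S carbinol and the R benzylic carbon of 18 are carried over unchanged and the syn arrangement of 18 appears as the 2,3-trans ring of 19. The step needs closure through the secondary oxygen and at C7a only: the primary oxygen, equally five atoms from C7a, is blocked by a trityl group that cannot migrate, addition of the alkoxide to the aldehyde is reversible and unproductive, and fluorine is the only leaving group on ring A and sits on the one carbon the tether can reach.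

**Step 12**
Reactants: 19 (2S,3R)-2-(4-benzyloxy-3,5-dimethoxyphenyl)-7-methoxy-3-[(trityloxy)methyl]-2,3-dihydrobenzofuran-5-carbaldehyde; 20 malonic acid
Product: 22 (E)-3-[(2S,3R)-2-(4-benzyloxy-3,5-dimethoxyphenyl)-7-methoxy-3-[(trityloxy)methyl]-2,3-dihydrobenzofuran-5-yl]acrylic acid, via arylidenemalonic acid 21 (not isolated)
Conditions: pyridine, piperidine (cat.), 90 °C
Reagents that add atoms: none
Why: Knoevenagel condensation under Doebner conditions: the piperidine-catalysed condensation gives the arylidenemalonic acid, which loses CO2 in hot pyridine to give the conjugated acid with the thermodynamically favoured E geometry; trityl ether, benzyl ether and both stereocenters are inert to the weak base.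

**Step 13**
Reactants: 22 (E)-3-[(2S,3R)-2-(4-benzyloxy-3,5-dimethoxyphenyl)-7-methoxy-3-[(trityloxy)methyl]-2,3-dihydrobenzofuran-5-yl]acrylic acid
Product: 23 (E)-3-[(2S,3R)-2-(4-hydroxy-3,5-dimethoxyphenyl)-3-(hydroxymethyl)-7-methoxy-2,3-dihydrobenzofuran-5-yl]acrylic acid (CNP0224723.1)
Conditions: BCl3, C6HMe5, CH2Cl2, −78 to −30 °C; then H2O
Reagents that add atoms: none
Why: Lewis-acid ether cleavage: BCl3 ionises the aryl benzyl ether (aided by chelation with a neighbouring methoxy group) and the trityl ether at low temperature, pentamethylbenzene traps the benzyl cation by Friedel–Crafts alkylation, and water hydrolyses the boron esters, while aryl methyl ethers, the acrylic acid and the dihydrofuran ring are expected to survive at −78 to −30 °C.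

**Compound list**

1 | 5-iodovanillin (4-hydroxy-3-iodo-5-methoxybenzaldehyde) | COc1cc(C=O)cc(I)c1O | starting material
2 | 4-formyl-2-iodo-6-methoxyphenyl fluorosulfonate | COc1cc(C=O)cc(I)c1OS(=O)(=O)F | intermediate
3 | 4-fluoro-3-iodo-5-methoxybenzaldehyde | COc1cc(C=O)cc(I)c1F | intermediate
4 | 2-(4-fluoro-3-iodo-5-methoxyphenyl)-1,3-dioxolane | COc1cc(C2OCCO2)cc(I)c1F | intermediate
5 | (2-ethoxy-2-oxoethyl)zinc bromide | CCOC(=O)C[Zn]Br | starting material
6 | ethyl 2-[5-(1,3-dioxolan-2-yl)-2-fluoro-3-methoxyphenyl]acetate | CCOC(=O)Cc1cc(C2OCCO2)cc(OC)c1F | intermediate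
7 | 2-[5-(1,3-dioxolan-2-yl)-2-fluoro-3-methoxyphenyl]acetic acid | OC(=O)Cc1cc(C2OCCO2)cc(OC)c1F | intermediate
8 | (S)-4-benzyloxazolidin-2-one | O=C1N[C@@H](Cc2ccccc2)CO1 | starting material
9 | 2-[5-(1,3-dioxolan-2-yl)-2-fluoro-3-methoxyphenyl]acetic pivalic anhydride | CC(C)(C)C(=O)OC(=O)Cc1cc(C2OCCO2)cc(OC)c1F | intermediate
10 | (S)-4-benzyl-3-{2-[5-(1,3-dioxolan-2-yl)-2-fluoro-3-methoxyphenyl]acetyl}oxazolidin-2-one | O=C(Cc1cc(C2OCCO2)cc(OC)c1F)N1[C@@H](Cc2ccccc2)COC1=O | intermediate
11 | syringaldehyde (4-hydroxy-3,5-dimethoxybenzaldehyde) | COc1cc(C=O)cc(OC)c1O | starting material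
12 | 4-benzyloxy-3,5-dimethoxybenzaldehyde | COc1cc(C=O)cc(OC)c1OCc1ccccc1 | intermediate
13 | (S)-4-benzyl-3-[(Z)-1-(dibutylboryloxy)-2-[5-(1,3-dioxolan-2-yl)-2-fluoro-3-methoxyphenyl]ethenyl]oxazolidin-2-one | CCCCB(CCCC)O/C(=C\c1cc(C2OCCO2)cc(OC)c1F)N1[C@@H](Cc2ccccc2)COC1=O | intermediate
14 | O-dibutylboryl derivative of aldol 15 (boron on the C3 oxygen of the propanoyl chain) | COc1cc([C@@H](OB(CCCC)CCCC)[C@@H](C(=O)N2[C@@H](Cc3ccccc3)COC2=O)c2cc(C3OCCO3)cc(OC)c2F)cc(OC)c1OCc1ccccc1 | intermediate
15 | (S)-4-benzyl-3-[(2S,3S)-3-(4-benzyloxy-3,5-dimethoxyphenyl)-2-[5-(1,3-dioxolan-2-yl)-2-fluoro-3-methoxyphenyl]-3-hydroxypropanoyl]oxazolidin-2-one | COc1cc([C@@H](O)[C@@H](C(=O)N2[C@@H](Cc3ccccc3)COC2=O)c2cc(C3OCCO3)cc(OC)c2F)cc(OC)c1OCc1ccccc1 | intermediate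
16 | (1S,2R)-1-(4-benzyloxy-3,5-dimethoxyphenyl)-2-[5-(1,3-dioxolan-2-yl)-2-fluoro-3-methoxyphenyl]propane-1,3-diol | COc1cc([C@@H](O)[C@@H](CO)c2cc(C3OCCO3)cc(OC)c2F)cc(OC)c1OCc1ccccc1 | intermediate
17 | 3-[(1S,2R)-1-(4-benzyloxy-3,5-dimethoxyphenyl)-1,3-dihydroxypropan-2-yl]-4-fluoro-5-methoxybenzaldehyde | COc1cc([C@@H](O)[C@@H](CO)c2cc(C=O)cc(OC)c2F)cc(OC)c1OCc1ccccc1 | intermediate
18 | 3-[(1S,2R)-1-(4-benzyloxy-3,5-dimethoxyphenyl)-1-hydroxy-3-(trityloxy)propan-2-yl]-4-fluoro-5-methoxybenzaldehyde | COc1cc([C@@H](O)[C@@H](COC(c2ccccc2)(c2ccccc2)c2ccccc2)c2cc(C=O)cc(OC)c2F)cc(OC)c1OCc1ccccc1 | intermediate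
19 | (2S,3R)-2-(4-benzyloxy-3,5-dimethoxyphenyl)-7-methoxy-3-[(trityloxy)methyl]-2,3-dihydrobenzofuran-5-carbaldehyde | COc1cc([C@H]2Oc3c(OC)cc(C=O)cc3[C@@H]2COC(c2ccccc2)(c2ccccc2)c2ccccc2)cc(OC)c1OCc1ccccc1 | intermediate
20 | malonic acid | OC(=O)CC(=O)O | starting material
21 | 2-{[(2S,3R)-2-(4-benzyloxy-3,5-dimethoxyphenyl)-7-methoxy-3-[(trityloxy)methyl]-2,3-dihydrobenzofuran-5-yl]methylidene}malonic acid | COc1cc([C@H]2Oc3c(OC)cc(C=C(C(=O)O)C(=O)O)cc3[C@@H]2COC(c2ccccc2)(c2ccccc2)c2ccccc2)cc(OC)c1OCc1ccccc1 | intermediate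
22 | (E)-3-[(2S,3R)-2-(4-benzyloxy-3,5-dimethoxyphenyl)-7-methoxy-3-[(trityloxy)methyl]-2,3-dihydrobenzofuran-5-yl]acrylic acid | COc1cc([C@H]2Oc3c(OC)cc(/C=C/C(=O)O)cc3[C@@H]2COC(c2ccccc2)(c2ccccc2)c2ccccc2)cc(OC)c1OCc1ccccc1 | intermediate
23 | (E)-3-[(2S,3R)-2-(4-hydroxy-3,5-dimethoxyphenyl)-3-(hydroxymethyl)-7-methoxy-2,3-dihydrobenzofuran-5-yl]acrylic acid | COc1cc([C@H]2Oc3c(OC)cc(/C=C/C(=O)O)cc3[C@@H]2CO)cc(OC)c1O | target

**Step count**

Total step count: 13. Longest linear sequence: 12 steps (steps 1–5 and 7–13); step 6 is the only step off the main line.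

**Steps most likely to fail**

Step 11 (ring closure). The alkoxide may be used up at the formyl group, by hemiacetal formation followed by hydride transfer between aldehyde molecules, faster than it closes onto the methoxy-flanked C7a. The base strength needed for closure may also be more than the aldehyde tolerates. The fallback keeps the O1–C7a closure but runs it on a nitrile, which activates the para carbon and is inert to alkoxide.
- It sets out from 18. I2 in aqueous NH3/THF at rt converts the aldehyde into 3-[(1S,2R)-1-(4-benzyloxy-3,5-dimethoxyphenyl)-1-hydroxy-3-(trityloxy)propan-2-yl]-4-fluoro-5-methoxybenzonitrile F4.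
- KN(SiMe3)2 in THF at 0 °C to rt closes the ring to (2S,3R)-2-(4-benzyloxy-3,5-dimethoxyphenyl)-7-methoxy-3-[(trityloxy)methyl]-2,3-dihydrobenzofuran-5-carbonitrile F5.
- iBu2AlH in toluene at −78 °C, followed by hydrolysis of the aldimine with aqueous citric acid, returns the route at aldehyde 19.

Step 1 (deoxyfluorination). Substitution at the doubly ortho-substituted ipso carbon may be incomplete, or fluoride may attack the aldehyde instead. The fallback makes the C–F bond by palladium catalysis after the iodide has been used.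
- It sets out from 1. Tf2O and pyridine in CH2Cl2 give 4-formyl-2-iodo-6-methoxyphenyl trifluoromethanesulfonate F1.
- Acetalisation as in step 2 gives 4-(1,3-dioxolan-2-yl)-2-iodo-6-methoxyphenyl trifluoromethanesulfonate F2.
- Negishi coupling with 5 under Pd(PPh3)4 in THF, selective for the C–I bond over the C–OTf bond, gives ethyl 2-{5-(1,3-dioxolan-2-yl)-3-methoxy-2-[(trifluoromethylsulfonyl)oxy]phenyl}acetate F3.
- Palladium-catalysed fluorination of the aryl triflate (CsF, [(cinnamyl)PdCl]2, tBuBrettPhos, toluene, 110 °C) returns the route at ester 6.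

Step 13 (global deprotection). The Lewis acid may ionise the benzylic C2–O1 bond next to the electron-rich aryl group (ring opening, chloride capture), or a methyl ether may be lost alongside the benzyl ether. The fallback removes both groups without a Lewis acid, before the alkene is present.
- It sets out from 19. Hydrogenolysis (H2 at 1 atm, Pd/C, EtOAc, rt, stopped when 19 is consumed) gives (2S,3R)-2-(4-hydroxy-3,5-dimethoxyphenyl)-7-methoxy-3-[(trityloxy)methyl]-2,3-dihydrobenzofuran-5-carbaldehyde F6.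
- 80% aqueous AcOH at 40 °C removes the trityl group to give (2S,3R)-2-(4-hydroxy-3,5-dimethoxyphenyl)-3-(hydroxymethyl)-7-methoxy-2,3-dihydrobenzofuran-5-carbaldehyde F7.
- Knoevenagel–Doebner condensation with 20 (pyridine, catalytic piperidine, 90 °C) passes through 2-{[(2S,3R)-2-(4-hydroxy-3,5-dimethoxyphenyl)-3-(hydroxymethyl)-7-methoxy-2,3-dihydrobenzofuran-5-yl]methylidene}malonic acid F8, which is not isolated, and returns the route at 23.

**Further compounds**

F1 | step 1 | 4-formyl-2-iodo-6-methoxyphenyl trifluoromethanesulfonate | COc1cc(C=O)cc(I)c1OS(=O)(=O)C(F)(F)F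
F2 | step 1 | 4-(1,3-dioxolan-2-yl)-2-iodo-6-methoxyphenyl trifluoromethanesulfonate | COc1cc(C2OCCO2)cc(I)c1OS(=O)(=O)C(F)(F)F
F3 | step 1 | ethyl 2-{5-(1,3-dioxolan-2-yl)-3-methoxy-2-[(trifluoromethylsulfonyl)oxy]phenyl}acetate | CCOC(=O)Cc1cc(C2OCCO2)cc(OC)c1OS(=O)(=O)C(F)(F)F
F4 | step 11 | 3-[(1S,2R)-1-(4-benzyloxy-3,5-dimethoxyphenyl)-1-hydroxy-3-(trityloxy)propan-2-yl]-4-fluoro-5-methoxybenzonitrile | COc1cc([C@@H](O)[C@@H](COC(c2ccccc2)(c2ccccc2)c2ccccc2)c2cc(C#N)cc(OC)c2F)cc(OC)c1OCc1ccccc1
F5 | step 11 | (2S,3R)-2-(4-benzyloxy-3,5-dimethoxyphenyl)-7-methoxy-3-[(trityloxy)methyl]-2,3-dihydrobenzofuran-5-carbonitrile | COc1cc([C@H]2Oc3c(OC)cc(C#N)cc3[C@@H]2COC(c2ccccc2)(c2ccccc2)c2ccccc2)cc(OC)c1OCc1ccccc1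
F6 | step 13 | (2S,3R)-2-(4-hydroxy-3,5-dimethoxyphenyl)-7-methoxy-3-[(trityloxy)methyl]-2,3-dihydrobenzofuran-5-carbaldehyde | COc1cc([C@H]2Oc3c(OC)cc(C=O)cc3[C@@H]2COC(c2ccccc2)(c2ccccc2)c2ccccc2)cc(OC)c1O
F7 | step 13 | (2S,3R)-2-(4-hydroxy-3,5-dimethoxyphenyl)-3-(hydroxymethyl)-7-methoxy-2,3-dihydrobenzofuran-5-carbaldehyde | COc1cc([C@H]2Oc3c(OC)cc(C=O)cc3[C@@H]2CO)cc(OC)c1O
F8 | step 13 | 2-{[(2S,3R)-2-(4-hydroxy-3,5-dimethoxyphenyl)-3-(hydroxymethyl)-7-methoxy-2,3-dihydrobenzofuran-5-yl]methylidene}malonic acid | COc1cc([C@H]2Oc3c(OC)cc(C=C(C(=O)O)C(=O)O)cc3[C@@H]2CO)cc(OC)c1O
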